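The earlier runs and the new flask come from a simulation with constants of no real substance, noise included.

Which of these flasks, alike but for temperature, held the most target at the end?

all flasks: substrate 10 mM (in portions, 2)

| flask | partner | capture agent | temperature | remark | time |
|---|---|---|---|---|---|
| dusk | 2.8 equiv | 3 mM | 0 °C | run made earlier; portions every 5.0 h |  |
| summer | 4.4 equiv | 3 mM | 25 °C | run made earlier; portions every 5.0 h |  |
| zeta | 2.00 equiv | 3.00 mM | 25 °C | the portions of substrate follow each other after 5.0 h, the first at the start | 25 h |
| alpha | 2.00 equiv | 3.00 mM | 5 °C | the portions of substrate follow each other after 5.0 h, the first at the start | 25 h |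
| gamma | 2.00 equiv | 3.00 mM | 45 °C | the portions of substrate follow each other after 5.0 h, the first at the start | 25 h |

- dusk (time / h: target / %, substrate / %): 3.00: 0, 47.0; 10.0: 1.2, 88.0; 20.0: 4.4, 73.7; 30.0: 2.6, 56.8; 40.0: 3.2, 46.4; 48.0: 5.1, 35.0; 72.0: 5.6, 18.3
- summer (time / h: target / %, substrate / %): 1.50: 9.1, 23.6; 2.50: 13.9, 13.6; 4.00: 17.2, 4.7; 6.00: 16.9, 28.4; 8.00: 18.2, 8.1; 12.0: 17.5, 0; 20.0: 14.9, 0

(readings scatter by 1 percentage point)

1. the flask with the highest amount of target, in percent of the substrate charged ("all alike" if they lie within 1.5 percentage points) (zeta / alpha / gamma / all alike)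
2. final target, as a percentage of the substrate charged, in zeta
3. final target, as a percentage of the substrate charged, in alpha
4. final target, as a percentage of the substrate charged, in gamma

- the analysis behind the earlier runs scatters by 1 percentage point, standard deviation

I worked in powers of ten. I defined the decade time D of a species as the time its pseudo-first-order loss takes to remove one power of ten. I held two such times against the stand: D_A for substrate, which I wanted shorter than the stand, and D_P for target, which I wanted longer. The stand is the time after the last portion, 20.0 h in each flask.

The summer readings gave D_A = 3.57 h and D_P = 138 h. The second is a loose reading, since target fell from 18.2% to 14.9%. Their ratio, the window W = D_P/D_A, came to 38.7. The dusk readings gave D_A = 90.9 h, so going from 25 °C to 0 °C stretched it 25.5-fold. I assumed that target's loss shifted by the same powers of ten, which keeps W constant. Unlike the forecast, I gave partner no part in substrate's loss.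

Zeta, at 25 °C, had its stand inside the window: longer than D_A and shorter than D_P. In alpha, D_A stretched to 47.6 h, longer than the stand, so by my count substrate remained. In gamma, D_A shrank to 0.268 h and D_P to 10.4 h, shorter than the stand, so by my count target was lost. I chose zeta.

The forecast also chose zeta, with 13% in zeta, 4% in alpha and 3% in gamma, saying of target that “Afterwards it decays slowly”.

The simulation gave 15.0% in zeta, 5.49% in alpha and 2.79% in gamma, so zeta held more target than the others.

    substrate + open intermediate → side product (k = 83.0 M⁻¹ h⁻¹, Ea = 50.0 kJ mol⁻¹)
    substrate → open intermediate (k = 0.440 h⁻¹, Ea = 95.0 kJ mol⁻¹)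
    2 partner → homo product (k = 160 M⁻¹ h⁻¹, Ea = 40.0 kJ mol⁻¹)
    open intermediate + capture agent → trapped intermediate (k = 21.0 M⁻¹ h⁻¹, Ea = 50.0 kJ mol⁻¹)
    partner + open intermediate → target (k = 270 M⁻¹ h⁻¹, Ea = 66.0 kJ mol⁻¹)
    target → over-reaction product (k = 0.0100 h⁻¹, Ea = 93.0 kJ mol⁻¹)
    (constants at 25 °C)

Alpha still held 37.0% substrate at 25.0 h, but its partner was down to 1.18% of its charge, and at 250 h, with substrate at 0.00508%, alpha held 6.34% target. Gamma's target stood at 22.8% at 5.00 h and at 2.79% at 25.0 h. The neighbouring flask was gamma run at 20 °C, with amounts and time held. There D_A came to 6.82 h, and W put D_P at 264 h, so the stand of 20.0 h lay inside the window. That flask ended with 13.6% target.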